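**Retrosynthetic overview**
- The target is reached from its 7-O-benzyl ether by hydrogenolysis, and that ether from the 5,8-hydroquinone by methylation of the free O8 (O5 is chelated to the C4 carbonyl).
- Ring A is closed last. The C8–C8a bond forms in a 4π-opening/6π-closure cascade of a squarate-derived 4-hydroxycyclobutenone that already carries ring C (the pyranone) and ring B.
- That cyclobutenone comes from the bis(benzyloxy) adduct by exchange of the C3 benzyloxy group for methoxy. The adduct comes from a 5-magnesiated 2-aryl-4-pyranone and dibenzyl squarate (C4a–C5 bond).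
- Ring C is built first, from 4-methoxybut-3-en-2-one and 2,3-dimethoxybenzoyl chloride, then iodinated at C5. Ring B is bought.
- Feature used: C5, C6, C7 and C8 of ring A are four adjacent carbons that each carry an oxygen, and they map onto the four carbons of squaric acid. C4a and C8a are C5 and C6 of the pyranone.

Key step: step 7

Assumption: positions follow flavone numbering (ring A = C4a, C5–C8, C8a). For the monocyclic pyranone the numbering O1, C2 (aryl), C3, C4 (C=O), C5, C6 is kept in the text, so its C5 becomes C4a and its C6 becomes C8a. Compounds with a stereocentre are racemic, which does not matter because the target is achiral.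

**Step 1**
Reactants: 1 squaric acid
Product: 2 dibenzyl squarate [3,4-bis(benzyloxy)cyclobut-3-ene-1,2-dione]
Conditions: BnOH (4 equiv), toluene, reflux, Dean–Stark trap
Reagents that add atoms: benzyl alcohol, OCc1ccccc1
Why: Fischer-type esterification of the vinylogous diacid, which is acidic enough to catalyse itself, is driven to the diester by azeotropic removal of water.

**Step 2**
Reactants: 3 (E)-4-methoxybut-3-en-2-one; 4 2,3-dimethoxybenzoyl chloride
Product: 6 (4E)-1-(2,3-dimethoxyphenyl)-5-methoxypent-4-ene-1,3-dione, via lithium dienolate 5 (not isolated)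
Conditions: LiN(SiMe3)2 (2.1 equiv), 3 (2.1 equiv), THF, −78 °C; then 4 (1.0 equiv), −78 °C; aq. NH4Cl
Reagents that add atoms: none
Why: Kinetic deprotonation of the methyl group gives a cross-conjugated enolate that is C-acylated by the aroyl chloride (crossed Claisen-type acylation), the second equivalent of enolate taking up the acidic proton of the 1,3-diketone formed.

**Step 3**
Reactants: 6 (4E)-1-(2,3-dimethoxyphenyl)-5-methoxypent-4-ene-1,3-dione
Product: 7 2-(2,3-dimethoxyphenyl)-4H-pyran-4-one
Conditions: CF3CO2H (0.2 equiv), toluene, 23 °C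
Reagents that add atoms: none
Why: The enol oxygen of the aryl ketone adds to the β-methoxy enone terminus and methanol is lost (acid-catalysed oxa-Michael addition–elimination, the usual closure of 5-methoxypent-4-ene-1,3-diones to 4-pyranones).

**Step 4**
Reactants: 7 2-(2,3-dimethoxyphenyl)-4H-pyran-4-one
Product: 8 2-(2,3-dimethoxyphenyl)-5-iodo-4H-pyran-4-one
Conditions: I2 (1.5 equiv), pyridine–CH2Cl2 (1:1), DMAP (0.2 equiv), 23 °C; aq. Na2S2O3
Reagents that add atoms: iodine, II
Why: In the Johnson α-iodination of enones the amine adds reversibly to the unsubstituted β-carbon C6, the enolate is iodinated at C5 and the amine is eliminated, so iodine should enter at C5 and not at C3 beside the aryl-bearing C2, and the mild iodine source should leave the dimethoxyphenyl ring untouched.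

**Step 5**
Reactants: 8 2-(2,3-dimethoxyphenyl)-5-iodo-4H-pyran-4-one; 2 dibenzyl squarate
Product: 10 2,3-bis(benzyloxy)-4-[6-(2,3-dimethoxyphenyl)-4-oxo-4H-pyran-3-yl]-4-hydroxycyclobut-2-en-1-one (racemic), via pyranonylmagnesium chloride 9 (not isolated)
Conditions: iPrMgCl·LiCl (1.05 equiv), THF, −40 °C; then cannula transfer into 2 (1.3 equiv), THF, −78 °C; aq. NH4Cl at −78 °C
Reagents that add atoms: none
Why: Iodine–magnesium exchange on the carbonyl-activated alkenyl iodide should outrun attack on the weakly electrophilic pyranone carbonyl, and the alkenylmagnesium then adds 1,2 to one of the two equivalent squarate carbonyls (Grignard addition to a squarate ester), inverse addition at low temperature suppressing a second addition and the carbinol centre forming as a racemate.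

**Step 6**
Reactants: 10 2,3-bis(benzyloxy)-4-[6-(2,3-dimethoxyphenyl)-4-oxo-4H-pyran-3-yl]-4-hydroxycyclobut-2-en-1-one
Product: 11 2-(benzyloxy)-4-[6-(2,3-dimethoxyphenyl)-4-oxo-4H-pyran-3-yl]-4-hydroxy-3-methoxycyclobut-2-en-1-one (racemic)
Conditions: NaOMe (0.2 equiv), MeOH–THF (4:1), −20 to 0 °C; AcOH quench
Reagents that add atoms: methanol, CO
Why: Only the C3 benzyloxy group belongs to a vinylogous ester, so methoxide adds to C3 and benzyl oxide leaves (conjugate addition–elimination, vinylogous transesterification driven by the methanol solvent), whereas the C2 benzyloxy group on the α-carbon has no such pathway.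

**Step 7**
Reactants: 11 2-(benzyloxy)-4-[6-(2,3-dimethoxyphenyl)-4-oxo-4H-pyran-3-yl]-4-hydroxy-3-methoxycyclobut-2-en-1-one
Product: 14 7-(benzyloxy)-5,8-dihydroxy-6-methoxy-2-(2,3-dimethoxyphenyl)chromen-4-one, via dienylketene 12 (not isolated), via cyclohexadienone 13 (not isolated)
Conditions: degassed p-xylene (0.02 M), 135 °C, Ar
Reagents that add atoms: none
Why: Heating should open the strained cyclobutenone by conrotatory 4π electrocyclic ring opening to dienylketene 12, whose ketene C=C, former C2=C3 bond and pyranone C5=C6 bond form a 1,3,5-triene; thermal disrotatory 6π electrocyclisation closes the six-membered carbocycle (ring A) by joining the ketene carbon to pyranone C6 (the C8–C8a bond) and gives dienone 13, which enolises to the aromatic hydroquinone 14. The closest known reaction is the Moore rearrangement, the thermal ring expansion of 4-aryl-, 4-heteroaryl- and 4-alkenyl-4-hydroxycyclobutenones to hydroquinones. The step needs torquoselectivity in the ring opening, and the hydroxyl group secures it: as the strongest donor on the breaking bond it rotates outward and so turns the pyranonyl group inward, next to the ketene. Site selectivity is secured by the substrate because the other neighbour of the attachment carbon is the C4 carbonyl carbon, so only C6–H can enter a six-membered closure. The single sp3 centre that forms (C8a of 13) disappears on tautomerisation, so no stereocentre has to be controlled. The order of the ring A oxygens is copied from the cyclobutenone: carbinol oxygen to O5, C3 methoxy to O6, C2 benzyloxy to O7, ketene oxygen to O8.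

**Step 8**
Reactants: 14 7-(benzyloxy)-5,8-dihydroxy-6-methoxy-2-(2,3-dimethoxyphenyl)chromen-4-one
Product: 15 7-(benzyloxy)-5-hydroxy-6,8-dimethoxy-2-(2,3-dimethoxyphenyl)chromen-4-one
Conditions: MeI (1.2 equiv), K2CO3 (1.5 equiv), acetone, 23 °C, Ar
Reagents that add atoms: iodomethane, CI
Why: Williamson etherification should take place only at the free 8-hydroxyl, because the 5-hydroxyl is hydrogen-bonded to the C4 carbonyl and is alkylated only under forcing conditions, while exclusion of air keeps the hydroquinone from oxidising to the quinone.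

**Step 9**
Reactants: 15 7-(benzyloxy)-5-hydroxy-6,8-dimethoxy-2-(2,3-dimethoxyphenyl)chromen-4-one
Product: 16 5,7-dihydroxy-6,8-dimethoxy-2-(2,3-dimethoxyphenyl)chromen-4-one (5,7-dihydroxy-6,8,2',3'-tetramethoxyflavone)
Conditions: H2 (1 atm), 10% Pd/C, EtOAc–MeOH, 23 °C
Reagents that add atoms: none
Why: Catalytic hydrogenolysis of the benzyl aryl ether is fast at atmospheric pressure and should be complete before the C2–C3 double bond of the flavone is reduced, the methyl ethers being inert.

**Compound list**
1 | squaric acid (3,4-dihydroxycyclobut-3-ene-1,2-dione) | O=C1C(O)=C(O)C1=O | starting material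
2 | dibenzyl squarate [3,4-bis(benzyloxy)cyclobut-3-ene-1,2-dione] | O=C1C(=O)C(OCc2ccccc2)=C1OCc1ccccc1 | intermediate
3 | (E)-4-methoxybut-3-en-2-one | CO/C=C/C(C)=O | starting material
4 | 2,3-dimethoxybenzoyl chloride | COc1cccc(C(=O)Cl)c1OC | starting material
5 | lithium (3E)-4-methoxybuta-1,3-dien-2-olate | C=C(O[Li])/C=C/OC | intermediate
6 | (4E)-1-(2,3-dimethoxyphenyl)-5-methoxypent-4-ene-1,3-dione (drawn as the diketone, enolised in solution) | COc1cccc(C(=O)CC(=O)/C=C/OC)c1OC | intermediate
7 | 2-(2,3-dimethoxyphenyl)-4H-pyran-4-one | COc1cccc(-c2cc(=O)cco2)c1OC | intermediate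
8 | 2-(2,3-dimethoxyphenyl)-5-iodo-4H-pyran-4-one | COc1cccc(-c2cc(=O)c(I)co2)c1OC | intermediate
9 | [6-(2,3-dimethoxyphenyl)-4-oxo-4H-pyran-3-yl]magnesium chloride (LiCl complex) | COc1cccc(-c2cc(=O)c([Mg]Cl)co2)c1OC | intermediate
10 | 2,3-bis(benzyloxy)-4-[6-(2,3-dimethoxyphenyl)-4-oxo-4H-pyran-3-yl]-4-hydroxycyclobut-2-en-1-one (racemic) | O=C1C(OCc2ccccc2)=C(OCc2ccccc2)C1(O)c1coc(-c2cccc(OC)c2OC)cc1=O | intermediate
11 | 2-(benzyloxy)-4-[6-(2,3-dimethoxyphenyl)-4-oxo-4H-pyran-3-yl]-4-hydroxy-3-methoxycyclobut-2-en-1-one (racemic) | O=C1C(OCc2ccccc2)=C(OC)C1(O)c1coc(-c2cccc(OC)c2OC)cc1=O | intermediate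
12 | (3Z)-2-(benzyloxy)-4-[6-(2,3-dimethoxyphenyl)-4-oxo-4H-pyran-3-yl]-4-hydroxy-3-methoxybuta-1,3-dien-1-one | O=C=C(OCc1ccccc1)/C(OC)=C(/O)c1coc(-c2cccc(OC)c2OC)cc1=O | intermediate
13 | 7-(benzyloxy)-2-(2,3-dimethoxyphenyl)-5-hydroxy-6-methoxy-8aH-chromene-4,8-dione (racemic) | O=C1C(OCc2ccccc2)=C(OC)C(O)=C2C(=O)C=C(c3cccc(OC)c3OC)OC21 | intermediate
14 | 7-(benzyloxy)-5,8-dihydroxy-6-methoxy-2-(2,3-dimethoxyphenyl)chromen-4-one | COc1cccc(-c2cc(=O)c3c(O)c(OC)c(OCc4ccccc4)c(O)c3o2)c1OC | intermediate
15 | 7-(benzyloxy)-5-hydroxy-6,8-dimethoxy-2-(2,3-dimethoxyphenyl)chromen-4-one | COc1cccc(-c2cc(=O)c3c(O)c(OC)c(OCc4ccccc4)c(OC)c3o2)c1OC | intermediate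
16 | 5,7-dihydroxy-6,8-dimethoxy-2-(2,3-dimethoxyphenyl)chromen-4-one (5,7-dihydroxy-6,8,2',3'-tetramethoxyflavone) | COc1cccc(-c2cc(=O)c3c(O)c(OC)c(O)c(OC)c3o2)c1OC | target

**Step count**
Total: 9 steps. Longest linear sequence: 8 steps (steps 2–9, from 3 and 4 to 16). Step 1 is a one-step side branch that joins at step 5.

**Steps most likely to fail**

1. Step 7 (key step).
   - What may go wrong: closure onto the cross-conjugated C5=C6 bond of the pyranone may be slower than other fates of the ketene. The main ones are addition of the tertiary hydroxyl to the ketene after inward rotation (butenolide formation) and oligomerisation. The free hydroquinone may also oxidise during heating.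
   - Fallback: set out from 11 and silylate the carbinol (Me3SiCl, Et3N, DMAP, CH2Cl2) to give 2-(benzyloxy)-4-[6-(2,3-dimethoxyphenyl)-4-oxo-4H-pyran-3-yl]-3-methoxy-4-[(trimethylsilyl)oxy]cyclobut-2-en-1-one F1. This ether cannot lactonise and its siloxy group still rotates outward. Thermolysis (p-xylene, 135 °C) should give the mono-protected hydroquinone 7-(benzyloxy)-2-(2,3-dimethoxyphenyl)-8-hydroxy-6-methoxy-5-[(trimethylsilyl)oxy]chromen-4-one F2, in which only O8 is free. MeI and K2CO3 in acetone should then give 7-(benzyloxy)-2-(2,3-dimethoxyphenyl)-6,8-dimethoxy-5-[(trimethylsilyl)oxy]chromen-4-one F3. Methanolysis of the silyl ether (K2CO3, MeOH) comes back to the route at 15.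

2. Step 6.
   - What may go wrong: methoxide may deprotonate the tertiary alcohol and set off alkoxide-accelerated opening of the four-membered ring, or open the pyranone by conjugate addition at C6, faster than it exchanges the C3 alkoxy group.
   - Fallback: keep both benzyl ethers and differentiate O6 from O7 on the flavone, using only standard flavonoid selectivities. Set out from 10 and thermolyse it under the conditions of step 7 to give 6,7-bis(benzyloxy)-5,8-dihydroxy-2-(2,3-dimethoxyphenyl)chromen-4-one F4. Methylation of the free O8 (MeI, K2CO3, acetone) should give 6,7-bis(benzyloxy)-5-hydroxy-8-methoxy-2-(2,3-dimethoxyphenyl)chromen-4-one F5. Hydrogenolysis (H2, Pd/C) should give 5,6,7-trihydroxy-8-methoxy-2-(2,3-dimethoxyphenyl)chromen-4-one F6. One equivalent of BnBr with K2CO3 in DMF should alkylate the most acidic hydroxyl, O7 (para to the C4 carbonyl), to give 7-(benzyloxy)-5,6-dihydroxy-8-methoxy-2-(2,3-dimethoxyphenyl)chromen-4-one F7. MeI and K2CO3 then methylate O6 and leave the chelated O5, which comes back to the route at 15.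

3. Step 5.
   - What may go wrong: the β-alkoxy alkenylmagnesium may fragment by β-elimination of the ring oxygen, isopropylmagnesium chloride may add to the pyranone before the exchange, or the reagent may add twice to the squarate.
   - Fallback: set out from 8 and insert zinc directly (Zn dust, LiCl, THF, 25 °C) to give the less basic and thermally more robust [6-(2,3-dimethoxyphenyl)-4-oxo-4H-pyran-3-yl]zinc iodide F8. Its addition to 2 in the presence of MgCl2 (Lewis-acid-promoted carbonyl addition of an organozinc halide) comes back to the route at 10.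

**Further compounds**
F1 | step 7 | 2-(benzyloxy)-4-[6-(2,3-dimethoxyphenyl)-4-oxo-4H-pyran-3-yl]-3-methoxy-4-[(trimethylsilyl)oxy]cyclobut-2-en-1-one (racemic) | O=C1C(OCc2ccccc2)=C(OC)C1(O[Si](C)(C)C)c1coc(-c2cccc(OC)c2OC)cc1=O
F2 | step 7 | 7-(benzyloxy)-2-(2,3-dimethoxyphenyl)-8-hydroxy-6-methoxy-5-[(trimethylsilyl)oxy]chromen-4-one | COc1cccc(-c2cc(=O)c3c(O[Si](C)(C)C)c(OC)c(OCc4ccccc4)c(O)c3o2)c1OC
F3 | step 7 | 7-(benzyloxy)-2-(2,3-dimethoxyphenyl)-6,8-dimethoxy-5-[(trimethylsilyl)oxy]chromen-4-one | COc1cccc(-c2cc(=O)c3c(O[Si](C)(C)C)c(OC)c(OCc4ccccc4)c(OC)c3o2)c1OC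
F4 | step 6 | 6,7-bis(benzyloxy)-5,8-dihydroxy-2-(2,3-dimethoxyphenyl)chromen-4-one | COc1cccc(-c2cc(=O)c3c(O)c(OCc4ccccc4)c(OCc4ccccc4)c(O)c3o2)c1OC
F5 | step 6 | 6,7-bis(benzyloxy)-5-hydroxy-8-methoxy-2-(2,3-dimethoxyphenyl)chromen-4-one | COc1cccc(-c2cc(=O)c3c(O)c(OCc4ccccc4)c(OCc4ccccc4)c(OC)c3o2)c1OC
F6 | step 6 | 5,6,7-trihydroxy-8-methoxy-2-(2,3-dimethoxyphenyl)chromen-4-one | COc1cccc(-c2cc(=O)c3c(O)c(O)c(O)c(OC)c3o2)c1OC
F7 | step 6 | 7-(benzyloxy)-5,6-dihydroxy-8-methoxy-2-(2,3-dimethoxyphenyl)chromen-4-one | COc1cccc(-c2cc(=O)c3c(O)c(O)c(OCc4ccccc4)c(OC)c3o2)c1OC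
F8 | step 5 | [6-(2,3-dimethoxyphenyl)-4-oxo-4H-pyran-3-yl]zinc iodide | COc1cccc(-c2cc(=O)c([Zn]I)co2)c1OC
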